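**Retrosynthetic overview**
1. Target 13 ⇐ β‑bromo ketone 12 by methyl addition to the ring‑A ketone (carbinol centre set by equatorial attack).
2. 12 ⇐ bicyclo[3.1.0]hexanol 11 by a ring‑expanding bromination (cyclopentanone + CH2 → cyclohexanone, C–Br formed at the same time).
3. 11 ⇐ ketone 8 (silyl enol ether, Simmons–Smith); 8 ⇐ enone 7 (Wittig, =CHBr); 7 ⇐ achiral dienone 5 (enantioselective CuH desymmetrisation sets the spiro centre).
4. 5 ⇐ phenol 4 by oxidative dearomatisation with semipinacol ring expansion (cyclobutanol → cyclopentanone, spiro C–C bond); 4 ⇐ 4‑bromophenol 1 + 2,2‑dimethylcyclobutanone 2.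
5. Ring order: ring B comes from the arene, then the spiro cyclopentanone (first ring expansion), then six‑membered ring A (second ring expansion).

Assumption: 2,2‑dimethylcyclobutan‑1‑one is bought as a catalogue building block, and for the two chiral ligands (steps 3 and 7) the antipode used is the one that screening shows to give the drawn configuration.

**Step 1**
Reactants: 1 4‑bromophenol; 2 2,2‑dimethylcyclobutan‑1‑one
Product: 4 4‑(1‑hydroxy‑2,2‑dimethylcyclobutyl)phenol, via lithium 4‑lithiophenolate 3 (not isolated)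
Conditions: n‑BuLi (2.2 equiv), THF, −78 → 0 °C; then 2, −78 °C → rt; H2O
Reagents that add atoms: none
Why: Deprotonation and Br–Li exchange give the para‑lithiated phenolate, which adds 1,2 to the strained, electrophilic cyclobutanone (aryllithium carbonyl addition); the carbinol centre is racemic and is erased in step 2.

**Step 2**
Reactants: 4 4‑(1‑hydroxy‑2,2‑dimethylcyclobutyl)phenol
Product: 5 4,4‑dimethylspiro[4.5]deca‑6,9‑diene‑1,8‑dione
Conditions: PhI(OAc)2 (1.1 equiv), (CF3)2CHOH, 0 °C, 15 min
Reagents that add atoms: none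
Why: Oxidation of the phenol makes its para carbon electrophilic and the neighbouring cyclobutanol answers with a strain‑releasing 1,2‑shift of the more substituted ring carbon (CMe2) onto it, giving the cyclopentanone and the achiral spiro dienone (oxidative dearomatisation–semipinacol ring expansion).

**Step 3**
Reactants: 5 4,4‑dimethylspiro[4.5]deca‑6,9‑diene‑1,8‑dione
Product: 7 (5S)‑4,4‑dimethylspiro[4.5]dec‑6‑ene‑1,8‑dione, via silyl dienol ether 6 (not isolated)
Conditions: Cu(OAc)2 (5 mol %), DTBM‑SEGPHOS (5.5 mol %, antipode chosen for the 5S product), (EtO)2MeSiH (1.2 equiv), toluene, −20 °C; then 1 M HCl, THF, 0 °C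
Reagents that add atoms: none
Why: Ligated CuH delivers hydride to one of the two enantiotopic enone β‑carbons from the face away from the CMe2 group, and the silyl dienol ether formed is inert to a second reduction, so the spiro carbon becomes stereogenic (5S) under ligand control (enantioselective CuH conjugate reduction, desymmetrisation).

**Step 4**
Reactants: 7 (5S)‑4,4‑dimethylspiro[4.5]dec‑6‑ene‑1,8‑dione
Product: 8 (5S,8E)‑8‑(bromomethylidene)‑4,4‑dimethylspiro[4.5]dec‑6‑en‑1‑one
Conditions: [Ph3PCH2Br]Br (1.6 equiv), KOt‑Bu (1.5 equiv), THF, −78 °C; then 7, −78 → 0 °C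
Reagents that add atoms: (bromomethyl)triphenylphosphonium bromide, [Br-].BrC[P+](c1ccccc1)(c1ccccc1)c1ccccc1
Why: Wittig bromomethylenation takes place at the unhindered enone carbonyl and not at the neopentylic cyclopentanone; the 8E isomer (Br on the side of the ring CH2) is expected as the main product and is separated from 8Z on AgNO3‑impregnated silica.

**Step 5**
Reactants: 8 (5S,8E)‑8‑(bromomethylidene)‑4,4‑dimethylspiro[4.5]dec‑6‑en‑1‑one
Product: 9 {[(5S,8E)‑8‑(bromomethylidene)‑4,4‑dimethylspiro[4.5]deca‑1,6‑dien‑1‑yl]oxy}(trimethyl)silane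
Conditions: TMSOTf (1.3 equiv), Et3N (2 equiv), CH2Cl2, 0 °C
Reagents that add atoms: trimethylsilyl trifluoromethanesulfonate, C[Si](C)(C)OS(=O)(=O)C(F)(F)F
Why: Soft enolisation of the only ketone, which has a single enolisable α‑carbon, gives one silyl enol ether regioisomer (silyl enol ether formation).

**Step 6**
Reactants: 9 {[(5S,8E)‑8‑(bromomethylidene)‑4,4‑dimethylspiro[4.5]deca‑1,6‑dien‑1‑yl]oxy}(trimethyl)silane
Product: 10 (2S,4′E)‑4′‑(bromomethylidene)‑3,3‑dimethyl‑1‑[(trimethylsilyl)oxy]spiro[bicyclo[3.1.0]hexane‑2,1′‑cyclohex[2]ene]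
Conditions: Et2Zn (3 equiv), CH2I2 (3 equiv), CH2Cl2, 0 °C → rt
Reagents that add atoms: diiodomethane, ICI
Why: The electron‑rich silyl enol ether is cyclopropanated much faster than the bromodiene (Furukawa–Simmons–Smith reaction); both faces may react, and the two cyclopropane diastereomers converge in step 7.

**Step 7**
Reactants: 10 (2S,4′E)‑4′‑(bromomethylidene)‑3,3‑dimethyl‑1‑[(trimethylsilyl)oxy]spiro[bicyclo[3.1.0]hexane‑2,1′‑cyclohex[2]ene]
Product: 12 (3R,6S,9E)‑3‑bromo‑9‑(bromomethylidene)‑5,5‑dimethylspiro[5.5]undec‑7‑en‑1‑one, via cyclopropanol 11 (not isolated)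
Conditions: K2CO3 (cat.), MeOH, 0 °C; solvent switch to MeCN/CH2Cl2; CuBr2 (10 mol %), t‑Bu‑box (12 mol %, whichever enantiomer leads to the 3R bromide), N‑bromosuccinimide (1.1 equiv, slow addition), −40 °C, dark
Reagents that add atoms: N‑bromosuccinimide, O=C1CCC(=O)N1Br
Why: Proposed new method: the divalent‑copper alkoxide of cyclopropanol 11 undergoes inner‑sphere oxidation and β‑scission of the strained ring‑fusion C–C bond (the bond whose cleavage gives the more stable secondary radical, as in FeCl3‑ and silver‑mediated ring‑opening halogenations of bicyclo[n.1.0]alkan‑1‑ols), which expands the cyclopentane to the cyclohexanone of ring A; the C3 radical, still held to copper through the new ketone oxygen, is captured by the box‑ligated CuBr unit as a five‑membered trivalent‑copper chelate, and C–Br reductive elimination then fixes C3, so that the ligand rather than the remote spiro centre chooses the face (3R) while both cyclopropane diastereomers converge on one radical and N‑bromosuccinimide returns monovalent copper to CuBr2; the closest known reactions are the Saegusa–Ito FeCl3 ring expansion of siloxycyclopropanes to 3‑chlorocycloalkanones, copper‑catalysed ring‑opening functionalisations of cyclopropanols and carbonyl‑directed stereoconvergent metal capture of secondary alkyl radicals.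

**Step 8**
Reactants: 12 (3R,6S,9E)‑3‑bromo‑9‑(bromomethylidene)‑5,5‑dimethylspiro[5.5]undec‑7‑en‑1‑one
Product: 13 (1S,3R,6S,9E)‑3‑bromo‑9‑(bromomethylidene)‑1,5,5‑trimethylspiro[5.5]undec‑7‑en‑1‑ol
Conditions: CeCl3 (2 equiv), MeLi (1.8 equiv), THF, −78 °C; then 12, −78 °C; H2O
Reagents that add atoms: methyllithium, [Li]C
Why: The weakly basic organocerium reagent adds 1,2 without E1cB loss of HBr, and in the chair with equatorial bromine the axial methyl at C5 blocks axial attack, so methyl enters equatorially and the axial hydroxyl (1S, trans to Br) results (Imamoto organocerium addition).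

**Compound list**
1 | 4‑bromophenol | Oc1ccc(Br)cc1 | starting material
2 | 2,2‑dimethylcyclobutan‑1‑one | CC1(C)CCC1=O | starting material
3 | lithium 4‑lithiophenolate | [Li]Oc1ccc([Li])cc1 | intermediate
4 | 4‑(1‑hydroxy‑2,2‑dimethylcyclobutyl)phenol (racemic) | CC1(C)CCC1(O)c1ccc(O)cc1 | intermediate
5 | 4,4‑dimethylspiro[4.5]deca‑6,9‑diene‑1,8‑dione (achiral) | CC1(C)CCC(=O)C12C=CC(=O)C=C2 | intermediate
6 | (5S)‑8‑{[diethoxy(methyl)silyl]oxy}‑4,4‑dimethylspiro[4.5]deca‑6,8‑dien‑1‑one | CC1(C)CCC(=O)[C@@]12C=CC(O[Si](C)(OCC)OCC)=CC2 | intermediate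
7 | (5S)‑4,4‑dimethylspiro[4.5]dec‑6‑ene‑1,8‑dione | CC1(C)CCC(=O)[C@@]12C=CC(=O)CC2 | intermediate
8 | (5S,8E)‑8‑(bromomethylidene)‑4,4‑dimethylspiro[4.5]dec‑6‑en‑1‑one | CC1(C)CCC(=O)[C@@]12C=C/C(=C/Br)CC2 | intermediate
9 | {[(5S,8E)‑8‑(bromomethylidene)‑4,4‑dimethylspiro[4.5]deca‑1,6‑dien‑1‑yl]oxy}(trimethyl)silane | CC1(C)CC=C(O[Si](C)(C)C)[C@@]12C=C/C(=C/Br)CC2 | intermediate
10 | (2S,4′E)‑4′‑(bromomethylidene)‑3,3‑dimethyl‑1‑[(trimethylsilyl)oxy]spiro[bicyclo[3.1.0]hexane‑2,1′‑cyclohex[2]ene] (both cis‑fused cyclopropane diastereomers) | CC1(C)CC3CC3(O[Si](C)(C)C)[C@@]12C=C/C(=C/Br)CC2 | intermediate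
11 | (2S,4′E)‑4′‑(bromomethylidene)‑3,3‑dimethylspiro[bicyclo[3.1.0]hexane‑2,1′‑cyclohex[2]en]‑1‑ol (both cis‑fused cyclopropane diastereomers) | CC1(C)CC3CC3(O)[C@@]12C=C/C(=C/Br)CC2 | intermediate
12 | (3R,6S,9E)‑3‑bromo‑9‑(bromomethylidene)‑5,5‑dimethylspiro[5.5]undec‑7‑en‑1‑one | CC1(C)C[C@@H](Br)CC(=O)[C@@]12C=C/C(=C/Br)CC2 | intermediate
13 | (1S,3R,6S,9E)‑3‑bromo‑9‑(bromomethylidene)‑1,5,5‑trimethylspiro[5.5]undec‑7‑en‑1‑ol | CC1(C)C[C@@H](Br)C[C@](C)(O)[C@@]12C=C/C(=C/Br)CC2 | target

**Totals**
Total step count: 8. Longest linear sequence: 8 steps (fully linear from 1 and 2).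

**The three steps most likely to fail**

Step 3 (CuH desymmetrisation). The β‑carbons sit next to a crowded quaternary centre, so the bulky ligated CuH may react slowly or with modest enantioselectivity, and any 1,2‑reduction of the cyclopentanone would trigger aromatising fragmentation. The fallback is a biocatalytic desymmetrisation, a known reaction of 4,4‑disubstituted cyclohexa‑2,5‑dienones: an ene‑reductase of the old‑yellow‑enzyme family with NADPH recycled by glucose dehydrogenase and glucose in pH 7 buffer, screening the enzyme panel for the 5S product. It sets out from 5 and comes back to the route at 7, and it makes no compound outside the list (F0).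

Step 4 (Wittig bromomethylenation). The two flanks of the enone carbonyl (vinyl CH and ring CH2) are sterically similar, so the E/Z ratio may be close to 1:1; in the main route the Z isomer would have to be separated and re‑equilibrated photochemically (hν, cat. PhSSPh) for recycling. The fallback builds the alkene geometry from an enal instead and sets out from 7. Ph3P=CHOMe (from (methoxymethyl)triphenylphosphonium chloride and KOt‑Bu) gives (5S)‑8‑(methoxymethylidene)‑4,4‑dimethylspiro[4.5]dec‑6‑en‑1‑one F1, whose geometry does not matter. Dilute aqueous acid hydrolyses it to the conjugated enal (5S)‑4,4‑dimethyl‑1‑oxospiro[4.5]dec‑7‑ene‑8‑carbaldehyde F2. Tf2O with 2,6‑di‑tert‑butylpyridine then O‑triflates the aldehyde and removes the γ‑proton through the favoured s‑trans enal, giving (E)‑[(5S)‑4,4‑dimethyl‑1‑oxospiro[4.5]dec‑6‑en‑8‑ylidene]methyl trifluoromethanesulfonate F3 with oxygen on the CH2 side. Nickel‑catalysed triflate‑to‑bromide exchange (Ni(OAc)2, 1,5‑cyclooctadiene, LiBr, DMA/THF) replaces the triflate with retention, and the sequence comes back to the route at 8.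

Step 7 (proposed copper‑catalysed ring‑expanding bromination). External cyclopropane cleavage, direct reaction of N‑bromosuccinimide with the cyclopropanol or the bromodiene, or poor ligand control at C3 could each spoil it; the substrate itself gives almost no bias because the two arms of ring B are alike. The fallback uses known two‑electron chemistry and sets out from 10. FeCl3 in DMF (Saegusa–Ito ring expansion) gives (6S,9E)‑9‑(bromomethylidene)‑3‑chloro‑5,5‑dimethylspiro[5.5]undec‑7‑en‑1‑one F4. NaOAc in MeOH eliminates HCl to the enone (6S,9E)‑9‑(bromomethylidene)‑5,5‑dimethylspiro[5.5]undeca‑2,7‑dien‑1‑one F5. Conjugate addition of HBr (CH2Cl2, −40 °C) then gives 12 together with its C3 epimer (3S,6S,9E)‑3‑bromo‑9‑(bromomethylidene)‑5,5‑dimethylspiro[5.5]undec‑7‑en‑1‑one F6, which is separated by chromatography and returned to F5 with DBU. The sequence comes back to the route at 12.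

**Further compounds**
F0 | step 3 | none | none
F1 | step 4 | (5S)‑8‑(methoxymethylidene)‑4,4‑dimethylspiro[4.5]dec‑6‑en‑1‑one (E/Z mixture) | CC1(C)CCC(=O)[C@@]12C=CC(=COC)CC2
F2 | step 4 | (5S)‑4,4‑dimethyl‑1‑oxospiro[4.5]dec‑7‑ene‑8‑carbaldehyde | CC1(C)CCC(=O)[C@@]12CC=C(C=O)CC2
F3 | step 4 | (E)‑[(5S)‑4,4‑dimethyl‑1‑oxospiro[4.5]dec‑6‑en‑8‑ylidene]methyl trifluoromethanesulfonate | CC1(C)CCC(=O)[C@@]12C=C/C(=C/OS(=O)(=O)C(F)(F)F)CC2
F4 | step 7 | (6S,9E)‑9‑(bromomethylidene)‑3‑chloro‑5,5‑dimethylspiro[5.5]undec‑7‑en‑1‑one (C3 epimers) | CC1(C)CC(Cl)CC(=O)[C@@]12C=C/C(=C/Br)CC2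
F5 | step 7 | (6S,9E)‑9‑(bromomethylidene)‑5,5‑dimethylspiro[5.5]undeca‑2,7‑dien‑1‑one | CC1(C)CC=CC(=O)[C@@]12C=C/C(=C/Br)CC2
F6 | step 7 | (3S,6S,9E)‑3‑bromo‑9‑(bromomethylidene)‑5,5‑dimethylspiro[5.5]undec‑7‑en‑1‑one | CC1(C)C[C@H](Br)CC(=O)[C@@]12C=C/C(=C/Br)CC2
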